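The data come from a simulation on assumed constants, noise included.

- If I follow one partner molecule through a flask, I ask what chance it has of ending in target. I assume third substrate takes its own equivalents of partner first and that second substrate competes for the rest, which I call free partner.

- south-west: starting material 20 mM; partner 1 equiv; second substrate 2 equiv; third substrate 0.20 equiv; run made earlier
- flask: starting material 20 mM; partner 1.00 equiv; second substrate 1.00 equiv; third substrate 0.200 equiv; time 15 h

- south-west (time / h: target / %): 0.833: 24.1; 2.00: 18.8; 2.50: 17.2; 4.00: 9.2; 5.00: 6.0

(standard deviation of a reading: 1 percentage point)



- time up to 15 h at which target stands highest
- the amount of target, in percent of the starting material charged, at that time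
- earliest time at which at least nineteen twentieths of that best amount are there
- latest time at which they still are

- The south-west tail falls at 0.334 h⁻¹ as a reading, and running it back to time zero reads 31.8% as target made in that run.
- That run has 0.800 equiv of free partner, so on this reading 39.8% of it ends in target: this share is the partner's chance, a selectivity in the usual sense.
- The flask differs from the south-west run in one charge, with second substrate at 1.00 equiv against 2 equiv, which is half.
- I take the odds of target against second product to grow to twice their south-west value, to 1.32, so I reckon the flask's chance at 56.9%.
- The flask has the same 0.800 equiv of free partner, so I reckon 45.5% of target made in all in the flask, which is more than my reading for the south-west run.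
- The forecast gives a peak of 30% at 0.9 h, and a band from 0.45 h to 1.7 h. It places second substrate elsewhere than I do: “I assume the loss runs through the second substrate”.
- The flask peaks at 27.6% at 1.07 h, and its band runs from 0.712 h to 1.56 h.

    third substrate + partner → third product (k = 0.620 M⁻¹ s⁻¹)
    target → over-reaction product (k = 1.20 × 10⁻⁴ s⁻¹)
    starting material + partner → target (k = 0.0160 M⁻¹ s⁻¹)
    second substrate + partner → second product (k = 0.00710 M⁻¹ s⁻¹)
    2 starting material → self-condensation product (k = 0.00220 M⁻¹ s⁻¹)

- At 15.0 h the flask holds 48.6% of over-reaction product and 0.129% of target, so 60.9% of its free partner went through target, against the 39.8% read in the south-west run with twice the second substrate. The neighbour with 0.400 equiv of partner keeps the same third substrate charge, which leaves 0.200 equiv free, and that chance gives 12.2% made. That neighbour ends with 13.0% of over-reaction product, and its target peaks at 8.04%.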